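**Retrosynthetic overview**

1. Target ⇐ chelation-controlled O-demethylation ⇐ Rieche formylation of the one free arene position ⇐ bornane-fused benzoxepine methyl ether.
2. Key disconnection: the aryl-O–C2, aryl-CH2–C6 and C1–C7 bonds of the bornane are cut together, back to three components: 2,4-dihydroxy-6-methoxy-isovalerophenone, formaldehyde and (+)-α-pinene (o-quinone methide formation, hetero-Diels–Alder addition, acid-triggered Wagner–Meerwein shift with return of the aryloxide).
3. Ring order: the benzene ring and the bicyclo[3.1.1]heptane are bought; a dihydropyran closes transiently; then the pinane six-membered ring C1–C2–C3–C4–C5–C6 (the one through the CMe2 carbon) contracts to the cyclopentane made of the CH2-bearing CH, its neighbouring CH2, the bridgehead CH, the CMe2 carbon and the methyl-bearing quaternary carbon, while the cyclobutane grows to the second cyclopentane; the oxepane closes last.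
4. Enabling feature: the ether O (bornane C2) and the benzylic CH2 (bornane C6) are both endo and 1,3-cis across the methyl-bearing bridgehead C1. This is the footprint of an o-quinone methide added across C2=C3 of α-pinene anti to the gem-dimethyl bridge, followed by the shift of C6 from pinane C1 to C2. The single methyl ether on the benzene ring decides which phenol oxygen ends in the oxepane.
5. The aryl ketone comes from Friedel–Crafts acylation of 5-methoxyresorcinol with isovaleryl chloride.

Key step: step 2

Assumption: (+)-α-pinene is used in its commercial grade of high enantiomeric purity; the enantiomeric purity of the target is then that of the terpene, since no step touches its C5 stereocentre.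

Atom mapping used below: bornane C1, C2, C3, C4, C5, C6, C7 = pinane C2, C1, C7, C5, C4, C3, C6. Aryl positions (Ar-C1 to Ar-C6) follow the numbering of the ketone formed in step 1.

**Step 1**
Reactants: 1 5-methoxyresorcinol (5-methoxybenzene-1,3-diol); 2 isovaleryl chloride (3-methylbutanoyl chloride)
Product: 3 1-(2,4-dihydroxy-6-methoxyphenyl)-3-methylbutan-1-one
Conditions: AlCl3 (3 equiv), CH2Cl2/MeNO2, 0 °C to rt; ice/1 M HCl
Reagents that add atoms: none
Why: Friedel–Crafts acylation, in which the two equivalent ring positions para to a free hydroxyl (flanked by OH and OMe) should react in preference to the position between the two hydroxyls, and the aluminium chelate of the product resists a second acylation; no stereocentre is formed.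

**Step 2**
Reactants: 3 1-(2,4-dihydroxy-6-methoxyphenyl)-3-methylbutan-1-one; 4 formaldehyde (charged as paraformaldehyde); 5 (+)-α-pinene [(1R,5R)-2,6,6-trimethylbicyclo[3.1.1]hept-2-ene]
Product: 8 bornane-fused benzoxepine methyl ether (bornane 1R,2S,4R,6S; O on C2 endo; CH2 on C6 endo), via o-quinone methide 6 (not isolated), via pinane-fused chroman 7 (not isolated)
Conditions: (CH2O)n (1.3 equiv), 5 (5 equiv), NaOAc (0.1 equiv), AcOH, 80 °C; evaporate (toluene chase); TfOH (0.3 equiv), CH2Cl2/HFIP 4:1, −40 to 0 °C
Reagents that add atoms: none
Why: Proposed new method: acetate-buffered condensation of formaldehyde at Ar-C3 of 3 (the carbon between the two hydroxyls) and loss of water should give o-quinone methide 6, which adds across C2=C3 of 5 on the face anti to the gem-dimethyl bridge in an inverse-demand hetero-Diels–Alder reaction to give the cis-fused tertiary aryl ether 7; once the excess of 5 is evaporated, catalytic TfOH ionises the pinane C2–O bond of 7 with anti-periplanar participation of the C1–C6 cyclobutane bond, C6 migrates from pinane C1 to C2 (Wagner–Meerwein shift) and the tethered aryloxide returns to C1. The closest known reaction types are the three-component Knoevenagel/hetero-Diels–Alder union of acylphloroglucinols, formaldehyde and monoterpenes and the 2-chloropinane to bornyl chloride rearrangement; new is their coupling in one flask with a phenol oxygen as the returning nucleophile. Ring events: the dihydropyran of 7 closes by [4+2] cycloaddition, the pinane six-membered ring C1–C2–C3–C4–C5–C6 contracts to the cyclopentane C2–C3–C4–C5–C6 while the cyclobutane expands to the second cyclopentane, and the oxepane closes by 7-exo-tet attack of oxygen on pinane C1 anti to the departing C1–C6 bond. Stereocentres: the CH2-bearing carbon is set in the cycloaddition by the gem-dimethyl bridge, the quaternary carbon by the suprafacial 1,2-shift onto the face opposite the leaving oxygen, and the O-bearing carbon by inversion at pinane C1, so both new bonds of 8 are endo and all four centres derive from C1 and C5 of (1R,5R)-5. Selectivity needed, first, between the two phenol oxygens: the single methyl ether leaves the Ar-C2 hydroxyl as the only chelation partner of the ketone, so 6 should react as its Ar-C4 carbonyl tautomer and only that oxygen enters the ether. Selectivity needed, second, between bornyl, fenchyl and ring-opened p-menthadienyl outcomes: the endo CH2–aryl tether can deliver oxygen to pinane C1 only anti to C6, which pairs the C6 shift with fast internal return, and the endo secondary ether of 8 has no anti-periplanar bond whose migration leads to a stabilised cation, so it should not re-ionise.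

**Step 3**
Reactants: 8 bornane-fused benzoxepine methyl ether
Product: 9 formylated methyl ether (CHO on the ring carbon between the OMe carbon and the ether-O carbon; bornane 1R,2S,4R,6S)
Conditions: Cl2CHOMe (2 equiv), TiCl4 (3 equiv), CH2Cl2, −40 to 0 °C; ice-water
Reagents that add atoms: dichloromethyl methyl ether, COC(Cl)Cl; water, O
Why: Rieche formylation at the single unsubstituted ring position, which is activated by the para hydroxyl and two ortho alkoxy groups, while the endo bornyl ether should survive TiCl4 at low temperature; no stereocentre is touched.

**Step 4**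
Reactants: 9 formylated methyl ether
Product: 10 target CNP0246493.1
Conditions: MgI2·OEt2 (3 equiv), PhMe, 80 °C; then 1 M HCl
Reagents that add atoms: none
Why: Chelation-controlled O-demethylation, in which magnesium held between a carbonyl oxygen and the methoxy oxygen flanked by formyl and ketone activates only that O–CH3 bond for SN2 attack by iodide, whereas the bornyl C–O carbon is secondary, neopentyl-like and shielded on its backside (exo face) by the gem-dimethyl bridge; no stereocentre is touched.

**Compound list**

1 | 5-methoxyresorcinol (5-methoxybenzene-1,3-diol) | COc1cc(O)cc(O)c1 | starting material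
2 | isovaleryl chloride (3-methylbutanoyl chloride) | CC(C)CC(Cl)=O | starting material
3 | 1-(2,4-dihydroxy-6-methoxyphenyl)-3-methylbutan-1-one | CC(C)CC(=O)c1c(O)cc(O)cc1OC | intermediate
4 | formaldehyde (charged as paraformaldehyde) | C=O | starting material
5 | (+)-α-pinene, (1R,5R)-2,6,6-trimethylbicyclo[3.1.1]hept-2-ene | CC1=CC[C@@H]2C[C@H]1C2(C)C | starting material
6 | o-quinone methide, 5-hydroxy-3-methoxy-6-methylidene-4-(3-methylbutanoyl)cyclohexa-2,4-dien-1-one (not isolated) | CC(C)CC(=O)C1=C(O)C(=C)C(=O)C=C1OC | intermediate
7 | pinane-fused chroman: cis-fused hetero-Diels–Alder adduct with aryl O on pinane C2 and aryl CH2 on pinane C3, both anti to the gem-dimethyl bridge, (1S,2R,3S,5R) in pinane numbering; arene carries OH, isovaleryl and OMe (not isolated) | CC(C)CC(=O)c1c(O)c2C[C@@H]3C[C@@H]4C[C@@H](C4(C)C)[C@]3(C)Oc2cc1OC | intermediate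
8 | bornane-fused benzoxepine methyl ether: (1R,2S,4R,6S)-bornane with the ring O on C2 (endo) and the benzylic CH2 on C6 (endo); benzene ring, from the CH2-bearing carbon: C–OH, C–CO–CH2CH(CH3)2, C–OMe, C–H, C–O(bornyl) | CC(C)CC(=O)c1c(OC)cc2c(c1O)C[C@@H]1C[C@@H]3C[C@H](O2)[C@@]1(C)C3(C)C | intermediate
9 | formylated methyl ether: as 8, with CHO in place of the ring H | CC(C)CC(=O)c1c(OC)c(C=O)c2c(c1O)C[C@@H]1C[C@@H]3C[C@H](O2)[C@@]1(C)C3(C)C | intermediate
10 | CNP0246493.1: as 9, with OH in place of OMe | CC(C)CC(=O)c1c(O)c(C=O)c2c(c1O)C[C@@H]1C[C@@H]3C[C@H](O2)[C@@]1(C)C3(C)C | target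

**Step count and risks**

Total step count: 4. Longest linear sequence: 4 steps (1 → 3 → 8 → 9 → 10).

Steps most likely to fail:

1. Step 2 (Proposed new method). In the acid stage the 2-pinanyl cation may open its cyclobutane to a p-menthadienyl cation and lose a proton faster than C6 migrates. In the condensation stage the quinone methide may be captured by a second molecule of 3 (methylene-bridged dimer) before 5 adds. Fallback with known reaction types, setting out from 3 and returning at 8: Mannich reaction of 3 with 4 and morpholine (EtOH, rt) gives the Mannich base 1-[2,4-dihydroxy-6-methoxy-3-(morpholin-4-ylmethyl)phenyl]-3-methylbutan-1-one F1. Heating F1 with 5 in toluene at 110 °C (loss of morpholine, thermal o-quinone methide hetero-Diels–Alder reaction, no free formaldehyde present) gives chroman 7, which is isolated and purified. The pure ether 7 is then ionised on its own with SnCl4 in CH2Cl2 at −78 °C, under aprotic ion-pair conditions free of alkene and acetate, as a discrete 2-pinanyl to bornyl Wagner–Meerwein rearrangement to 8.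

2. Step 3. TiCl4 may ionise the secondary bornyl–O bond or the O–CH3 bond in competition with substitution at the crowded ring position. Fallback, setting out from 8 and returning at 10: the last two operations are reversed and strong Lewis acids avoided. Nucleophilic O-demethylation of 8 with NaSEt in DMF at 120 °C gives the dihydroxy ketone (de-O-methyl 8) F2. Vilsmeier–Haack formylation of F2 (POCl3, DMF, MeCN, 0 °C to rt; aqueous NaOAc) at the only free position, now ortho to a free hydroxyl, gives 10 directly.

3. Step 1. Acylation may occur between the two hydroxyls (symmetric 2,6-dihydroxy-4-methoxy isomer), and AlCl3 may remove the methyl ether. Fallback, setting out from 2 and returning at 3: the regiochemistry is fixed by protecting groups instead of directing effects. Friedel–Crafts acylation of phloroglucinol F3 with 2 (AlCl3, CH2Cl2/MeNO2) gives 1-(2,4,6-trihydroxyphenyl)-3-methylbutan-1-one F4. MOMCl/iPr2NEt (2.2 equiv, CH2Cl2, 0 °C) gives the bis-MOM ether 1-[2-hydroxy-4,6-bis(methoxymethoxy)phenyl]-3-methylbutan-1-one F5, the chelated hydroxyl staying free. MeI/K2CO3 in acetone at reflux methylates that hydroxyl to 1-[2-methoxy-4,6-bis(methoxymethoxy)phenyl]-3-methylbutan-1-one F6. HCl in MeOH at 40 °C removes both MOM groups to give 3.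

**Further compounds**

F1 | step 2 | 1-[2,4-dihydroxy-6-methoxy-3-(morpholin-4-ylmethyl)phenyl]-3-methylbutan-1-one | CC(C)CC(=O)c1c(O)c(CN2CCOCC2)c(O)cc1OC
F2 | step 3 | de-O-methyl 8 (dihydroxy ketone, bornane 1R,2S,4R,6S) | CC(C)CC(=O)c1c(O)cc2c(c1O)C[C@@H]1C[C@@H]3C[C@H](O2)[C@@]1(C)C3(C)C
F3 | step 1 | phloroglucinol (benzene-1,3,5-triol) | Oc1cc(O)cc(O)c1
F4 | step 1 | 1-(2,4,6-trihydroxyphenyl)-3-methylbutan-1-one | CC(C)CC(=O)c1c(O)cc(O)cc1O
F5 | step 1 | 1-[2-hydroxy-4,6-bis(methoxymethoxy)phenyl]-3-methylbutan-1-one | CC(C)CC(=O)c1c(O)cc(OCOC)cc1OCOC
F6 | step 1 | 1-[2-methoxy-4,6-bis(methoxymethoxy)phenyl]-3-methylbutan-1-one | CC(C)CC(=O)c1c(OC)cc(OCOC)cc1OCOC
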